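All runs were computed for substances that don't exist; noise was put on by code.

Which flask ends with most G, and does a slow feed of J cost any of it?

| flask | J | Z | E | temperature | remark | time |
|---|---|---|---|---|---|---|
| dawn | 20 mM | 60 mM | 40 mM | 35 °C | run made earlier |  |
| dusk | 10 mM | 60 mM | 40 mM | 50 °C | run made earlier |  |
| noon | 15 mM | 60 mM | 40 mM | 35 °C | run made earlier |  |
| autumn | 20 mM | 60 mM | 60 mM | 50 °C | run made earlier |  |
| alpha | 20 mM (fed, over 30 h) | 60.0 mM | 40.0 mM | 50 °C | all else is in the flask from the start; the feed brings no volume worth counting | 3.0 d |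
| epsilon | 20 mM (fed, over 30 h) | 60.0 mM | 40.0 mM |  | the addition at 30 °C, then warmed to 50 °C; the feed brings no volume worth counting | 3.0 d |
| beta | 20 mM (fed, over 3.0 h) | 60.0 mM | 40.0 mM | 50 °C | all else is in the flask from the start; the feed brings no volume worth counting | 3.0 d |
| delta | 20 mM | 60.0 mM | 40.0 mM |  | everything together at the start at 30 °C, warmed to 50 °C at 30 h | 3.0 d |
| theta | 20 mM | 60.0 mM | 40.0 mM | 50 °C | everything together at the start | 3.0 d |

- dawn (time / d: G / %, Q / %): 1.67: 57.1, 41.3; 4.00: 58.1, 41.0; 5.00: 58.5, 43.3; 6.00: 58.8, 41.1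
- dusk (time / d: G / %, Q / %): 0.250: 56.5, 39.0; 0.625: 58.6, 41.0; 1.67: 58.6, 40.9; 4.00: 58.0, 40.6
- noon (time / d: G / %, Q / %): 1.67: 58.6, 39.8; 4.00: 59.0, 41.4; 5.00: 59.2, 40.6; 8.00: 58.5, 40.4
- autumn (time / d: G / %, Q / %): 0.250: 66.3, 30.6; 0.625: 67.9, 31.3; 1.67: 67.6, 31.3; 4.00: 68.4, 31.8

(readings scatter by 0.5 percentage points)

- the flask with the highest amount of G, in percent of the J charged ("all alike" if they lie within 1.5 percentage points) (alpha / epsilon / beta / delta / theta / all alike)
- final G, as a percentage of the J charged, in alpha
- final G, as a percentage of the J charged, in epsilon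
- final G, as a percentage of the J charged, in beta
- final G, as a percentage of the J charged, in delta
- final G, as a percentage of the J charged, in theta

- a reading or a percentage of Q counts all its forms, free or not

In each earlier run, G and Q together reach nearly the whole of J, and their ratio follows cE. The split number s, the selectivity factor at 60 mM of Z, is the ratio G/Q per mM of E met by J. It is read from the last dusk reading:

s = 0.0357 mM⁻¹

The last autumn reading gives 0.0358 mM⁻¹, from a different charge of E.

My own bracket for alpha starts from above. If J meets E at its full charge, the G share is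

s·cE/(1 + s·cE) = 58.8%

From below, the first dusk reading leaves 4.50% of J unaccounted for, so J's time constant is about

1.93 h

That time constant, read with E and Z near their charges, is shorter than the feed by a factor of 15.5, so early in the feed of alpha J reacts about as it arrives; as E and Z are used, J lasts longer. The first dusk reading comes 3.11 time constants in, at t = 6 h; G reads 56.5% there and 58.6% at the next reading, so in dusk E stood at least until t. Crediting the full share of G to the part of the feed delivered by t, and none to the rest, gives my rough floor for alpha: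

floor ≈ 58.8% · t/tf = 11.8%

The forecast says all alike and puts alpha at 58%, with a range of 54.5% to 60.5%, on the ground that “Feeding therefore changes nothing”. Its 58% lies inside the bracket, just under the top.

Alpha gives 42.8%, inside the bracket and 15 percentage points under the forecast. Delta ends highest at 58.5%, with epsilon at 55.1%, beta at 55.3% and theta at 56.9%.

    E + Q ⇌ X, settled at all times (K = 15.0 M⁻¹, ΔH = −48.0 kJ mol⁻¹)
    J + Z → Q (k = 4.10 M⁻¹ h⁻¹, Ea = 70.0 kJ mol⁻¹)
    E + Z → L (k = 1.40 M⁻¹ h⁻¹, Ea = 67.0 kJ mol⁻¹)
    J + E → G (k = 10.0 M⁻¹ h⁻¹, Ea = 65.0 kJ mol⁻¹)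
    (constants at 50 °C)

Read through s, alpha's final split corresponds to cE = 21.0 mM, about half of the charge. Epsilon's corresponds to 34.4 mM. At the end of the feed, E stood at 11.2% of its charge in alpha and 45.4% in epsilon. At 3.00 d, alpha still holds 0.24% of its J. Left until 30.0 d, alpha keeps G at 42.8%, but E falls from 2.95% to 0% of its charge, and Z from 30.9% to 28.5%.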